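## Structural features

Broussoflavonol C is a flavonol: a 3-hydroxy-4H-chromen-4-one (rings A and C fused) that carries aryl ring B at C2 through the C2–C1' bond. Ring A is a phloroglucinol-type ring with free hydroxyls at C5 and C7 and, at C8, a 2-methylbut-3-en-2-yl (1,1-dimethylallyl) group whose quaternary carbon sits between O7 and the ring oxygen O1 on C8a. Ring B is a pentasubstituted benzene with prenyl groups at C2' and C3', a catechol at C4' and C5' and hydrogen only at C6', so four substituents stand in a row and the C2' prenyl group crowds the C2–C1' bond and the 3-hydroxyl. The molecule has no stereocentre, so no stereocentres stand next to each other; the only geometric element on the way is an enone double bond that disappears. The fragile features are three alkenes ortho to hydroxyls (C3' prenyl/O4', C8 dimethylallyl/O7, C2' prenyl/O3), which add the hydroxyl under protic or strong Lewis acid, and the catechol and 3-hydroxypyranone, which oxidise in basic air; the alkenes also exclude hydrogenolysis, electrophilic oxidants and boron halides. The real difficulty is regiochemical: ring B must be made without arene prenylation, the inverted prenyl group must go to C8 and not C6, and the oxygen next to it, not the one at C5, must become O1. The key step uses the vicinal pair O4'/O5' with C1' para to O4' and the prenyl groups at C2' and C3': these map onto a 3-alkoxyfuran (ring oxygen to O5', alkoxy oxygen to O4', the prenylated β- and α-carbons to C3' and C2') and a propiolate (C1' and C6').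

## Logic of the disconnections

23 back to 21. The last forward operation breaks the four O–CH2 acetal bonds at O5, O7, O4' and O5'. Carrying these oxygens as identical acetals lets every earlier step run in hydride, hydroxide or peroxide without touching a phenol. The demand is a cleavage without protic acid, because three of the hydroxyls set free lie next to alkenes.

21 back to 19. O1–C2 and C3–O3 are cut, which opens ring C to an open-chain enone with a free hydroxyl on ring A. One oxidative cyclisation then closes ring C and installs O3 together. The gain is two arenes joined by three carbons. The demand is that the phenoxide closes in the six-membered mode and that only the hydroxyl beside the quaternary carbon is free.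

19 back to 13 and 18. The Cα=Cβ bond (C3=C2 of the later ring C) is cut as an aldol condensation. This divides the molecule into halves of similar size, each with one ring and all its substituents. The forward step must work with an ortho-substituted aldehyde and a hindered methyl ketone under base only.

18 back to 17. The O–CH2 bonds at the oxygens that become O5 and O7 are removed. The gain is that 17 needs no protecting group during the rearrangement that makes it. The demand is site selectivity between the two hydroxyls ortho to the acetyl group, so that the one flanked by the quaternary carbon stays free.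

17 back to 16, then to 14 and 15. The bond from the ring carbon (future C8) to the quaternary carbon is cut by a retro-[3,3] shift, which moves the allyl unit to the para oxygen as a prenyl ether; the O–CH2 bond is then cut. The inversion of the allyl group in the forward shift is what turns a prenyl ether into the 1,1-dimethylallyl group. The symmetry of 16 makes the two ortho carbons identical and the acetyl group blocks the para carbon. The forward step must run cool enough that the new group does not rearrange further or cyclise.

13 back to 12, 11 and 10. No skeletal bond is cut. The carbon on C1' is taken back from aldehyde through alcohol to ester, and the O5'–CH2 acetal bond is removed. This brings ring B to the form in which the ring-forming step delivers it.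

10 back to 7 and 8. C1'–C2' and C5'–C6' are cut and O5' is reconnected to C2' as a bridge. Ring B becomes a five-membered heteroaromatic diene and a two-carbon alkyne ester. Atom mapping: ring oxygen of 7 to O5', its unsubstituted α-carbon to C5', the alkoxy carbon to C4', the prenylated β- and α-carbons to C3' and C2', the ester-bearing carbon of 8 to C1' and its terminal carbon to C6'. All five substituents of ring B are then in place before the ring exists. The forward step needs one orientation of addition and one direction of bridge opening.

7 back to 4 and 5. The bond from the α-carbon (future C2') to the prenyl CH2 is cut and the lactone carbonyl is restored. The ring oxygen and the alkoxy group are then already fixed in the right relation. The forward step needs an allyl metal that bonds through its CH2 end and adds faster than it deprotonates.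

4 back to 3, then to 1 and 2. The acetal O–CH2 bond and the bond from C3 (future C3') to the prenyl CH2 are cut. This leads to a cheap five-membered vinylogous acid and a prenyl donor. The demand is C- over O-allylation and one allylation, not two.

## Other disconnections considered

Alternative 1: The cut is at the CH2–CH bond of both prenyl groups on ring B. In the forward step, methyl 2,3-bis(bromomethyl)-4,5-bis(pivaloyloxy)benzoate A1 is coupled twice with 4,4,5,5-tetramethyl-2-(2-methylprop-1-en-1-yl)-1,3,2-dioxaborolane A2 under palladium–diphosphine catalysis with a phosphate base, to give methyl 2,3-bis(3-methylbut-2-en-1-yl)-4,5-bis(pivaloyloxy)benzoate A3. No ring is formed.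
- In its favour: ring B is taken from an existing arene, benzylic sp3–sp2 Suzuki coupling is a known reaction type, and the linear prenyl constitution is fixed by the boronate. All intermediates are bench-stable, and on ease of handling this is better than the chosen plan, which passes through the acid-sensitive 7 and an organobarium reagent. The pivalates come off with base, which is the equal of the chosen acetals in avoiding acid.
- Against it: A1 is an ortho-bis(benzylic) dibromide, so after the first oxidative addition the neighbouring CH2Br can be lost by 1,4-elimination. After the first coupling, the second benzylpalladium species sits next to a new alkene and can insert into it. The precursor of A1 needs a 2,3-dimethyl-4,5-dioxygenated benzoate and a double radical bromination that must stop at one bromine per methyl group. The pivalates of A3 would not survive the hydride reduction or the hydroxide condensation, so two protecting-group steps are added before the route can rejoin at 12.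
- Comparison: this alternative decorates a ring, whereas the chosen plan builds the ring with its substituents. It relies on two catalytic couplings at adjacent sites, against one cycloaddition followed by an ionisation. Step count is about equal if the dimethyl arene can be bought and longer if not.

Alternative 2: The cuts are at C8–C8a and C6–C7 of ring A. In the forward step, 3-ethoxycyclobut-2-en-1-one A4 opens thermally to a vinylketene, which adds to triisopropyl[(3,3-dimethylpent-4-en-1-yn-1-yl)oxy]silane A5. Four-electron ring opening, six-electron closure and tautomerisation then give 5-ethoxy-2-(2-methylbut-3-en-2-yl)-3-(triisopropylsilyloxy)phenol A6.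
- In its favour: the quaternary carbon arrives on the alkyne and can only end at C8. The three oxygens of ring A emerge differentiated in one step (free at C8a, silyl at O7, ethyl at O5). On this point it is better than the chosen plan, which depends on the symmetry of 16 in step 9 and on steric discrimination in step 10.
- Against it: A6 has no acetyl group and must be acylated at C4a in competition with C6. A4 and A5 each need several steps, whereas 17 is two steps from 14, which already carries the acetyl carbon. The O5 ethyl ether would need a Lewis acid dealkylation at the end, although another alkoxy group could be chosen. Ring B, the harder ring, is not addressed, so this complements the chosen key step and does not replace it.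
- Comparison: both are pericyclic sequences that end in aromatisation and are equal in mechanistic economy. For ring A this alternative is longer by several steps.

Alternative 3: The cut is at C4–C4a. In the forward step, (Z)-3-[3,5-bis(allyloxy)-2-(2-methylbut-3-en-2-yl)phenoxy]-3-[4,5-bis(allyloxy)-2,3-bis(3-methylbut-2-en-1-yl)phenyl]prop-2-enoic acid A7 is activated as a mixed anhydride under buffered conditions and acylates C4a, the only free carbon ortho to the aryl ether oxygen. This gives 5,7-bis(allyloxy)-2-[4,5-bis(allyloxy)-2,3-bis(3-methylbut-2-en-1-yl)phenyl]-8-(2-methylbut-3-en-2-yl)-4H-chromen-4-one A8.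
- In its favour: O1 is fixed by the aryl ether bond before the ring closes and only the six-membered closure is possible. The ring-size question of step 12 cannot arise, which is better than the chosen plan. The allyl ethers are removed by zerovalent palladium under neutral conditions, the equal of the acid-free cleavage chosen for step 13.
- Against it: A8 has no oxygen at C3. With seven other alkenes present, electrophilic oxidants are excluded and a deprotonation–borylation–oxidation sequence adds steps. The activating anhydride releases a strong acid next to prenyl groups and can itself acylate the very electron-rich rings. A7 needs an oxa-Michael addition of a hindered phenol to an arylpropiolate with control of alkene geometry. That propiolate would be made from 13, and the phenol partner needs the same differentiation as 18.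
- Comparison: this alternative lies downstream of the chosen key step and is two to three steps longer from 13. It uses electrophilic aromatic substitution where the chosen plan uses conjugate addition and oxidation.

Key step: step 4

Assumption: 1 is written as the dione but reacts as its enol, 4-hydroxyfuran-2(5H)-one; intermediates 6, 9 and 20 are racemic and their stereocentres are destroyed before 23, which has none.

Step 1
Reactants: 1 tetronic acid; 2 prenyl acetate (3-methylbut-2-en-1-yl acetate)
Product: 3 4-hydroxy-3-(3-methylbut-2-en-1-yl)furan-2(5H)-one
Conditions: Pd(PPh3)4 (3 mol%), Et3N, THF, 50 °C; 1 in excess (1.5 equiv)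
Reagents that add atoms: none
Why: Tsuji–Trost allylation: zerovalent palladium ionises 2 to a 1,1-dimethyl-π-allyl complex, which the soft tetronate anion should attack through C3 at the unsubstituted terminus to give the linear prenyl group. O-Allylated material is re-ionised by the catalyst and funnelled to the C3 product, and the excess of 1 holds back a second allylation.

Step 2
Reactants: 3 4-hydroxy-3-(3-methylbut-2-en-1-yl)furan-2(5H)-one
Product: 4 4-(methoxymethoxy)-3-(3-methylbut-2-en-1-yl)furan-2(5H)-one
Conditions: MOMCl, i-Pr2NEt, CH2Cl2, 0 °C
Reagents that add atoms: chloromethyl methyl ether (MOMCl), COCCl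
Why: O-Alkylation of the vinylogous carboxylic acid by the hard alkoxymethyl chloride should give the 4-O-acetal and leave the lactone carbonyl as the only electrophilic site. The acetal survives organometallic, hydride, hydroxide and peroxide reagents and is later removed together with the other three.

Step 3
Reactants: 4 4-(methoxymethoxy)-3-(3-methylbut-2-en-1-yl)furan-2(5H)-one; 5 prenyl chloride (1-chloro-3-methylbut-2-ene)
Product: 7 4-(methoxymethoxy)-2,3-bis(3-methylbut-2-en-1-yl)furan, via lactol 6 (not isolated)
Conditions: BaI2, lithium biphenylide, THF, rt; 5, −78 °C; then 4, −78 °C; aq. NH4Cl; PPTS (cat.), 4 Å MS, CH2Cl2, 0 °C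
Reagents that add atoms: none
Why: Proposed new method: prenylbarium chloride, which bonds to carbonyl carbon through its unsubstituted CH2 terminus (α-selective allylbarium addition, established for aldehydes and ketones), is asked here to add once to the vinylogous carbonate carbonyl of 4; the cyclic barium lactolate should persist at −78 °C and so prevent a second addition, and the strongly nucleophilic reagent should add faster than it deprotonates C5. Lactol 6 then loses water under mild anhydrous acid through an oxocarbenium ion and loss of a C5 proton, the known aromatisation that follows organometallic addition to, or hydride reduction of, furan-2(5H)-ones.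

Step 4
Reactants: 7 4-(methoxymethoxy)-2,3-bis(3-methylbut-2-en-1-yl)furan; 8 ethyl propiolate
Product: 10 ethyl 5-hydroxy-4-(methoxymethoxy)-2,3-bis(3-methylbut-2-en-1-yl)benzoate, via 7-oxanorbornadiene cycloadduct 9 (not isolated)
Conditions: 8 (3 equiv), PhMe, 60 °C; then PPTS (10 mol%), CH2Cl2, 0 °C to rt
Reagents that add atoms: none
Why: The electron-rich 3-alkoxyfuran 7 and the ynoate 8 should combine in a normal-demand Diels–Alder reaction, the closest known type being the cycloaddition of 3-alkoxyfurans with acetylenic esters followed by opening of the 7-oxanorbornadiene to a phenol. Ring B closes by an intermolecular [4+2] cycloaddition that forms C5'–C6' and C1'–C2' in one asynchronous event and leaves the furan oxygen as a bridge between C2' and C5' in 9. The orientation is set by the enol ether: the unsubstituted α-carbon next to the alkoxy carbon has the largest HOMO coefficient and bonds to the β-carbon of 8, so the ester-bearing carbon joins the prenylated α-carbon and the ester ends para to O4'. On mild acid the bridge opens at C2'–O and not at C5'–O, because only the C2' cation is delocalised through C3' onto the acetal oxygen at C4' as an oxocarbenium ion. Loss of the C5' proton then aromatises the ring and leaves the former bridge oxygen as the 5'-hydroxyl. No stereocentre survives: the two bridgehead centres of racemic 9 are destroyed on aromatisation. The step also needs chemoselectivity against the two prenyl alkenes, which do not react with a propiolate under thermal conditions without a strong Lewis acid. The acetal should be retained because the acid is weak and the medium aprotic.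

Step 5
Reactants: 10 ethyl 5-hydroxy-4-(methoxymethoxy)-2,3-bis(3-methylbut-2-en-1-yl)benzoate
Product: 11 ethyl 4,5-bis(methoxymethoxy)-2,3-bis(3-methylbut-2-en-1-yl)benzoate
Conditions: MOMCl, i-Pr2NEt, CH2Cl2, 0 °C to rt
Reagents that add atoms: chloromethyl methyl ether (MOMCl), COCCl
Why: Base-mediated O-alkylation of the one free phenol. It gives both catechol oxygens the same protecting group, stable to the hydride, hydroxide and peroxide steps ahead.

Step 6
Reactants: 11 ethyl 4,5-bis(methoxymethoxy)-2,3-bis(3-methylbut-2-en-1-yl)benzoate
Product: 12 [4,5-bis(methoxymethoxy)-2,3-bis(3-methylbut-2-en-1-yl)phenyl]methanol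
Conditions: i-Bu2AlH (2.5 equiv), CH2Cl2, −78 to 0 °C
Reagents that add atoms: none
Why: Reduction of the aryl ester to the benzylic alcohol by the aluminium hydride; full reduction is chosen over partial reduction because it can neither stall nor over-run. Acetals and isolated alkenes are inert to the reagent at this temperature.

Step 7
Reactants: 12 [4,5-bis(methoxymethoxy)-2,3-bis(3-methylbut-2-en-1-yl)phenyl]methanol
Product: 13 4,5-bis(methoxymethoxy)-2,3-bis(3-methylbut-2-en-1-yl)benzaldehyde
Conditions: MnO2 (activated, excess), CH2Cl2, rt
Reagents that add atoms: none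
Why: Heterogeneous oxidation of a benzylic alcohol by MnO2 stops at the aldehyde and leaves prenyl alkenes and acetals untouched.

Step 8
Reactants: 14 2,4,6-trihydroxyacetophenone; 15 prenyl bromide (1-bromo-3-methylbut-2-ene)
Product: 16 1-[2,6-dihydroxy-4-(3-methylbut-2-en-1-yloxy)phenyl]ethanone
Conditions: 15 (1.0 equiv), K2CO3, acetone, reflux
Reagents that add atoms: none
Why: Williamson etherification: the 4-hydroxyl is the most acidic and the only one not hydrogen-bonded to the carbonyl, so one equivalent of 15 with a weak carbonate base should alkylate there. A slight excess of 14 limits double alkylation and C-alkylation.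

Step 9
Reactants: 16 1-[2,6-dihydroxy-4-(3-methylbut-2-en-1-yloxy)phenyl]ethanone
Product: 17 1-[2,4,6-trihydroxy-3-(2-methylbut-3-en-2-yl)phenyl]ethanone
Conditions: Eu(fod)3 (10 mol%; fod = 6,6,7,7,8,8,8-heptafluoro-2,2-dimethyloctane-3,5-dionate), CHCl3, 60 °C
Reagents that add atoms: none
Why: Aromatic Claisen rearrangement ([3,3]) catalysed by the oxophilic europium chelate: the prenyl ether delivers its dimethyl-substituted terminus to the ortho carbon and so creates the quaternary 2-methylbut-3-en-2-yl group. Both ortho carbons of 16 are equivalent by symmetry and the para carbon carries the acetyl group, so one product is possible and no Cope shift can follow. The low temperature avoids the abnormal Claisen pathway and cyclisation onto the flanking hydroxyls.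

Step 10
Reactants: 17 1-[2,4,6-trihydroxy-3-(2-methylbut-3-en-2-yl)phenyl]ethanone
Product: 18 1-[2-hydroxy-4,6-bis(methoxymethoxy)-3-(2-methylbut-3-en-2-yl)phenyl]ethanone
Conditions: MOMCl (2.2 equiv), i-Pr2NEt, CH2Cl2, 0 °C to rt
Reagents that add atoms: chloromethyl methyl ether (MOMCl), COCCl
Why: Selective O-alkylation: O4–H is free and the most acidic; of the two ortho hydroxyls, O2–H is wedged between the quaternary carbon and the acetyl group and holds the carbonyl in a hydrogen bond, with the acetyl methyl turned toward O6, so the second acetal should go to O6. The hydroxyl left free is therefore the one next to the quaternary carbon, the future O1.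

Step 11
Reactants: 13 4,5-bis(methoxymethoxy)-2,3-bis(3-methylbut-2-en-1-yl)benzaldehyde; 18 1-[2-hydroxy-4,6-bis(methoxymethoxy)-3-(2-methylbut-3-en-2-yl)phenyl]ethanone
Product: 19 (E)-3-[4,5-bis(methoxymethoxy)-2,3-bis(3-methylbut-2-en-1-yl)phenyl]-1-[2-hydroxy-4,6-bis(methoxymethoxy)-3-(2-methylbut-3-en-2-yl)phenyl]prop-2-en-1-one
Conditions: KOH, EtOH/H2O, 0 °C to rt
Reagents that add atoms: none
Why: Claisen–Schmidt condensation: the enolate of 18 adds to the non-enolisable aldehyde 13 and E1cB loss of water gives the E enone. The four acetals and the three alkenes are stable to hydroxide at room temperature.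

Step 12
Reactants: 19 (E)-3-[4,5-bis(methoxymethoxy)-2,3-bis(3-methylbut-2-en-1-yl)phenyl]-1-[2-hydroxy-4,6-bis(methoxymethoxy)-3-(2-methylbut-3-en-2-yl)phenyl]prop-2-en-1-one
Product: 21 2-[4,5-bis(methoxymethoxy)-2,3-bis(3-methylbut-2-en-1-yl)phenyl]-3-hydroxy-5,7-bis(methoxymethoxy)-8-(2-methylbut-3-en-2-yl)-4H-chromen-4-one, via trans-3-hydroxyflavanone 20 (not isolated)
Conditions: H2O2 (30% aq.), NaOH, MeOH, 0 °C to rt
Reagents that add atoms: hydrogen peroxide, OO
Why: Algar–Flynn–Oyamada reaction: conjugate addition of the 2'-phenoxide (six-membered closure, O1–C2), trapping of the enolate by hydrogen peroxide at C3 and oxidation of 20 give the flavonol. Alkaline peroxide attacks only the enone, so the electron-rich alkenes are spared, and the two stereocentres of racemic 20 disappear on dehydrogenation.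

Step 13
Reactants: 21 2-[4,5-bis(methoxymethoxy)-2,3-bis(3-methylbut-2-en-1-yl)phenyl]-3-hydroxy-5,7-bis(methoxymethoxy)-8-(2-methylbut-3-en-2-yl)-4H-chromen-4-one
Product: 23 broussoflavonol C, via pentakis(trimethylsilyl) ether 22 (not isolated)
Conditions: Me3SiOTf (10 equiv), 2,2'-bipyridyl (15 equiv), MeCN, 0 °C to rt; then H2O
Reagents that add atoms: none
Why: Cleavage of aryl methoxymethyl ethers by the silyl triflate–bipyridyl pair: each acetal is converted to the aryl silyl ether and an N-(methoxymethyl)pyridinium salt, and water then hydrolyses both. No free protic acid is present, so the alkenes ortho to the liberated hydroxyls (C3'/O4', C8/O7, C2'/O3) should not add them.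

Compound list

1 | tetronic acid (furan-2,4(3H,5H)-dione) | O=C1CC(=O)CO1 | starting material
2 | prenyl acetate (3-methylbut-2-en-1-yl acetate) | CC(=O)OCC=C(C)C | starting material
3 | 4-hydroxy-3-(3-methylbut-2-en-1-yl)furan-2(5H)-one | CC(C)=CCC1=C(O)COC1=O | intermediate
4 | 4-(methoxymethoxy)-3-(3-methylbut-2-en-1-yl)furan-2(5H)-one | COCOC1=C(CC=C(C)C)C(=O)OC1 | intermediate
5 | prenyl chloride (1-chloro-3-methylbut-2-ene) | CC(C)=CCCl | starting material
6 | 4-(methoxymethoxy)-2,3-bis(3-methylbut-2-en-1-yl)-2,5-dihydrofuran-2-ol (racemic lactol) | COCOC1=C(CC=C(C)C)C(O)(CC=C(C)C)OC1 | intermediate (not isolated)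
7 | 4-(methoxymethoxy)-2,3-bis(3-methylbut-2-en-1-yl)furan | COCOc1coc(CC=C(C)C)c1CC=C(C)C | intermediate
8 | ethyl propiolate | CCOC(=O)C#C | starting material
9 | ethyl 5-(methoxymethoxy)-1,6-bis(3-methylbut-2-en-1-yl)-7-oxabicyclo[2.2.1]hepta-2,5-diene-2-carboxylate (racemic; bridgeheads joined by the oxygen bridge) | CCOC(=O)C1=CC2OC1(CC=C(C)C)C(CC=C(C)C)=C2OCOC | intermediate (not isolated)
10 | ethyl 5-hydroxy-4-(methoxymethoxy)-2,3-bis(3-methylbut-2-en-1-yl)benzoate | CCOC(=O)c1cc(O)c(OCOC)c(CC=C(C)C)c1CC=C(C)C | intermediate
11 | ethyl 4,5-bis(methoxymethoxy)-2,3-bis(3-methylbut-2-en-1-yl)benzoate | CCOC(=O)c1cc(OCOC)c(OCOC)c(CC=C(C)C)c1CC=C(C)C | intermediate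
12 | [4,5-bis(methoxymethoxy)-2,3-bis(3-methylbut-2-en-1-yl)phenyl]methanol | OCc1cc(OCOC)c(OCOC)c(CC=C(C)C)c1CC=C(C)C | intermediate
13 | 4,5-bis(methoxymethoxy)-2,3-bis(3-methylbut-2-en-1-yl)benzaldehyde | O=Cc1cc(OCOC)c(OCOC)c(CC=C(C)C)c1CC=C(C)C | intermediate
14 | 2,4,6-trihydroxyacetophenone | CC(=O)c1c(O)cc(O)cc1O | starting material
15 | prenyl bromide (1-bromo-3-methylbut-2-ene) | CC(C)=CCBr | starting material
16 | 1-[2,6-dihydroxy-4-(3-methylbut-2-en-1-yloxy)phenyl]ethanone | CC(=O)c1c(O)cc(OCC=C(C)C)cc1O | intermediate
17 | 1-[2,4,6-trihydroxy-3-(2-methylbut-3-en-2-yl)phenyl]ethanone | CC(=O)c1c(O)cc(O)c(C(C)(C)C=C)c1O | intermediate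
18 | 1-[2-hydroxy-4,6-bis(methoxymethoxy)-3-(2-methylbut-3-en-2-yl)phenyl]ethanone | CC(=O)c1c(OCOC)cc(OCOC)c(C(C)(C)C=C)c1O | intermediate
19 | (E)-3-[4,5-bis(methoxymethoxy)-2,3-bis(3-methylbut-2-en-1-yl)phenyl]-1-[2-hydroxy-4,6-bis(methoxymethoxy)-3-(2-methylbut-3-en-2-yl)phenyl]prop-2-en-1-one | C=CC(C)(C)c1c(O)c(C(=O)/C=C/c2cc(OCOC)c(OCOC)c(CC=C(C)C)c2CC=C(C)C)c(OCOC)cc1OCOC | intermediate
20 | trans-2-[4,5-bis(methoxymethoxy)-2,3-bis(3-methylbut-2-en-1-yl)phenyl]-3-hydroxy-5,7-bis(methoxymethoxy)-8-(2-methylbut-3-en-2-yl)chroman-4-one (racemic; the 2R,3R enantiomer is drawn) | CC(C)=CCc1c(CC=C(C)C)c(OCOC)c(OCOC)cc1[C@@H]2[C@H](C(=O)c3c(OCOC)cc(OCOC)c(C(C)(C)C=C)c3O2)O | intermediate (not isolated)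
21 | 2-[4,5-bis(methoxymethoxy)-2,3-bis(3-methylbut-2-en-1-yl)phenyl]-3-hydroxy-5,7-bis(methoxymethoxy)-8-(2-methylbut-3-en-2-yl)-4H-chromen-4-one | C=CC(C)(C)c1c(OCOC)cc(OCOC)c2c(=O)c(O)c(-c3cc(OCOC)c(OCOC)c(CC=C(C)C)c3CC=C(C)C)oc12 | intermediate
22 | 2-[2,3-bis(3-methylbut-2-en-1-yl)-4,5-bis(trimethylsilyloxy)phenyl]-8-(2-methylbut-3-en-2-yl)-3,5,7-tris(trimethylsilyloxy)-4H-chromen-4-one | C=CC(C)(C)c1c(O[Si](C)(C)C)cc(O[Si](C)(C)C)c2c(=O)c(O[Si](C)(C)C)c(-c3cc(O[Si](C)(C)C)c(O[Si](C)(C)C)c(CC=C(C)C)c3CC=C(C)C)oc12 | intermediate (not isolated)
23 | broussoflavonol C, 2-[4,5-dihydroxy-2,3-bis(3-methylbut-2-en-1-yl)phenyl]-3,5,7-trihydroxy-8-(2-methylbut-3-en-2-yl)-4H-chromen-4-one | C=CC(C)(C)c1c(O)cc(O)c2c(=O)c(O)c(-c3cc(O)c(O)c(CC=C(C)C)c3CC=C(C)C)oc12 | target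

Total step count: 13 steps. Longest linear sequence: 10 steps (steps 1 to 7 and 11 to 13, from 1 to 23); the ring A branch (steps 8 to 10) has 3 steps and joins at step 11.

Least certain steps

Step 3 (bears the label of a new method). The likely failures are deprotonation of 4 at C5 in place of addition, a second addition after collapse of the lactolate, bonding through the substituted allyl terminus, and hydrolysis of the enol acetal during dehydration. The fallback uses known chemistry only and sets out from 4. Reduction with i-Bu2AlH at −78 °C and mild acidic work-up (the known lactone-to-furan reduction) gives 3-(methoxymethoxy)-4-(3-methylbut-2-en-1-yl)furan F1. Lithiation with n-BuLi at the α-position flanked by the ring oxygen and the acetal oxygen, then Me3SiCl, gives [3-(methoxymethoxy)-4-(3-methylbut-2-en-1-yl)furan-2-yl]trimethylsilane F2. A second lithiation at the only remaining α-position and alkylation with 15 gives [3-(methoxymethoxy)-4,5-bis(3-methylbut-2-en-1-yl)furan-2-yl]trimethylsilane F3. Protodesilylation with n-Bu4NF returns to the route at 7.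

Step 4 (key step). The cycloaddition may be slow at the prenyl-bearing α-carbon, so that the acid-sensitive diene decomposes or is alkenylated at C5 in an open-chain Michael sense. The acetal may also be lost from the oxocarbenium stage of the ring opening. The fallback sets out from 7 and uses propynal, a more electrophilic dienophile with the same polarisation and already at the aldehyde oxidation level. The same cycloaddition and opening give 5-hydroxy-4-(methoxymethoxy)-2,3-bis(3-methylbut-2-en-1-yl)benzaldehyde F4. O-Alkylation with MOMCl and i-Pr2NEt returns to the route at 13, so that 10, 11 and 12 are bypassed.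

Step 10. The second acetalisation may not discriminate between the two hydroxyls ortho to the acetyl group. The fallback moves the differentiation before the rearrangement and sets out from 16. Mono-alkylation with one equivalent of MOMCl (the two hydroxyls are equivalent, and the remaining one becomes chelated) gives 1-[2-hydroxy-6-(methoxymethoxy)-4-(3-methylbut-2-en-1-yloxy)phenyl]ethanone F5. Claisen rearrangement with Eu(fod)3, directed to the carbon between O2 and O4 by bond fixation in the chelated hydroxy ketone, gives 1-[2,4-dihydroxy-6-(methoxymethoxy)-3-(2-methylbut-3-en-2-yl)phenyl]ethanone F6. Alkylation of the one non-chelated hydroxyl (O4) with MOMCl returns to the route at 18.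

Step 12. The oxidative cyclisation may close in the five-membered mode by attack at the α-carbon, because the alkoxy group ortho to the carbonyl on ring A and the prenyl group ortho to the enone on ring B twist the enone. The fallback separates ring closure from oxidation and sets out from 19. Oxa-Michael cyclisation with NaOAc in refluxing EtOH gives 2-[4,5-bis(methoxymethoxy)-2,3-bis(3-methylbut-2-en-1-yl)phenyl]-5,7-bis(methoxymethoxy)-8-(2-methylbut-3-en-2-yl)chroman-4-one F7, in which ring C is already six-membered. Enolisation with LiN(SiMe3)2 at −78 °C and hydroxylation with 2-(phenylsulfonyl)-3-phenyloxaziridine gives 20, isolated in this case. Dehydrogenation of 20 with alkaline hydrogen peroxide returns to the route at 21.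

Further compounds

F1 | step 3 | 3-(methoxymethoxy)-4-(3-methylbut-2-en-1-yl)furan | COCOc1cocc1CC=C(C)C
F2 | step 3 | [3-(methoxymethoxy)-4-(3-methylbut-2-en-1-yl)furan-2-yl]trimethylsilane | COCOc1c([Si](C)(C)C)occ1CC=C(C)C
F3 | step 3 | [3-(methoxymethoxy)-4,5-bis(3-methylbut-2-en-1-yl)furan-2-yl]trimethylsilane | COCOc1c([Si](C)(C)C)oc(CC=C(C)C)c1CC=C(C)C
F4 | step 4 | 5-hydroxy-4-(methoxymethoxy)-2,3-bis(3-methylbut-2-en-1-yl)benzaldehyde | O=Cc1cc(O)c(OCOC)c(CC=C(C)C)c1CC=C(C)C
F5 | step 10 | 1-[2-hydroxy-6-(methoxymethoxy)-4-(3-methylbut-2-en-1-yloxy)phenyl]ethanone | CC(=O)c1c(O)cc(OCC=C(C)C)cc1OCOC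
F6 | step 10 | 1-[2,4-dihydroxy-6-(methoxymethoxy)-3-(2-methylbut-3-en-2-yl)phenyl]ethanone | CC(=O)c1c(O)c(C(C)(C)C=C)c(O)cc1OCOC
F7 | step 12 | 2-[4,5-bis(methoxymethoxy)-2,3-bis(3-methylbut-2-en-1-yl)phenyl]-5,7-bis(methoxymethoxy)-8-(2-methylbut-3-en-2-yl)chroman-4-one (racemic) | C=CC(C)(C)c1c(OCOC)cc(OCOC)c2C(=O)CC(c3cc(OCOC)c(OCOC)c(CC=C(C)C)c3CC=C(C)C)Oc12
A1 | alternative 1 | methyl 2,3-bis(bromomethyl)-4,5-bis(pivaloyloxy)benzoate | COC(=O)c1cc(OC(=O)C(C)(C)C)c(OC(=O)C(C)(C)C)c(CBr)c1CBr
A2 | alternative 1 | 4,4,5,5-tetramethyl-2-(2-methylprop-1-en-1-yl)-1,3,2-dioxaborolane | CC(C)=CB1OC(C)(C)C(C)(C)O1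
A3 | alternative 1 | methyl 2,3-bis(3-methylbut-2-en-1-yl)-4,5-bis(pivaloyloxy)benzoate | COC(=O)c1cc(OC(=O)C(C)(C)C)c(OC(=O)C(C)(C)C)c(CC=C(C)C)c1CC=C(C)C
A4 | alternative 2 | 3-ethoxycyclobut-2-en-1-one | CCOC1=CC(=O)C1
A5 | alternative 2 | triisopropyl[(3,3-dimethylpent-4-en-1-yn-1-yl)oxy]silane | C=CC(C)(C)C#CO[Si](C(C)C)(C(C)C)C(C)C
A6 | alternative 2 | 5-ethoxy-2-(2-methylbut-3-en-2-yl)-3-(triisopropylsilyloxy)phenol | CCOc1cc(O)c(C(C)(C)C=C)c(O[Si](C(C)C)(C(C)C)C(C)C)c1
A7 | alternative 3 | (Z)-3-[3,5-bis(allyloxy)-2-(2-methylbut-3-en-2-yl)phenoxy]-3-[4,5-bis(allyloxy)-2,3-bis(3-methylbut-2-en-1-yl)phenyl]prop-2-enoic acid | OC(=O)/C=C(\Oc1cc(OCC=C)cc(OCC=C)c1C(C)(C)C=C)c1cc(OCC=C)c(OCC=C)c(CC=C(C)C)c1CC=C(C)C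
A8 | alternative 3 | 5,7-bis(allyloxy)-2-[4,5-bis(allyloxy)-2,3-bis(3-methylbut-2-en-1-yl)phenyl]-8-(2-methylbut-3-en-2-yl)-4H-chromen-4-one | C=CC(C)(C)c1c(OCC=C)cc(OCC=C)c2c(=O)cc(-c3cc(OCC=C)c(OCC=C)c(CC=C(C)C)c3CC=C(C)C)oc12
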